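## Retrosynthetic overview
1. Vitekwangin B comes from a last-step TBDPS removal. The dihydronaphthalene ring is closed just before that by an intramolecular amine-catalysed aldol condensation (C3=C4) of a 2-(3-oxopropyl)benzaldehyde, so ring B is the only ring formed.
2. The 1,2-trans stereodiad (C1/C2) is set in one metal-free step: an enamine-catalysed SN1 α-alkylation of 4,4-diethoxybutanal with an o-(hydroxymethyl)benzhydryl cation (the proposed new step).
3. The benzhydrol comes from a bromo-phenol-aldehyde and 3,4-dimethoxyphenylmagnesium bromide. The aryl bromide is converted to CH2OH, which is later oxidised to the aryl aldehyde needed for the aldol ring closure.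

Assumptions:
- NBS brominates 3-hydroxy-2-methoxybenzaldehyde para to OH (C6).
- 4,4-Diethoxybutanal is made from the commercial nitrile by DIBAL-H reduction, with the imine hydrolysed by the aqueous work-up.
- The enantiomer of the diphenylprolinol silyl ether is chosen to give the required C2 configuration.

## Route

**Step 1**
Reactants: 1 (3-hydroxy-2-methoxybenzaldehyde)
Product: 2 (6-bromo-3-hydroxy-2-methoxybenzaldehyde)
Conditions: NBS, MeCN, 0 °C → rt
Reagents that add atoms: NBS, O=C1CCC(=O)N1Br
Why: Electrophilic aromatic bromination is directed para to the free phenol, which places Br at C6. This carbon becomes C4a of the target.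

**Step 2**
Reactants: 2
Product: 3 (6-bromo-3-(tert-butyldiphenylsilyloxy)-2-methoxybenzaldehyde)
Conditions: TBDPSCl, imidazole, DMF, rt
Reagents that add atoms: TBDPSCl, CC(C)(C)[Si](Cl)(c1ccccc1)c1ccccc1
Why: Silyl protection of the phenol is needed for the organometallic steps. It is removed at the end by buffered fluoride without touching the enal.

**Step 3**
Reactants: 3; 4 (4-bromo-1,2-dimethoxybenzene)
Product: 5 ((6-bromo-3-(TBDPSO)-2-methoxyphenyl)(3,4-dimethoxyphenyl)methanol, racemic)
Conditions: 4, Mg, THF, reflux to make the Grignard reagent; then add 3, THF, 0 °C → rt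
Reagents that add atoms: 3,4-dimethoxyphenylmagnesium bromide, COc1ccc([Mg]Br)cc1OC
Why: Grignard 1,2-addition to the aldehyde builds the diarylmethine carbon (C1) and leaves the aryl bromide intact. The carbinol is racemic, which is acceptable because it is ionised in step 6.

**Step 4**
Reactants: 5
Product: 6 ((3,4-dimethoxyphenyl)[6-(hydroxymethyl)-2-methoxy-3-(TBDPSO)phenyl]methanol, racemic)
Conditions: n-BuLi (2.2 equiv), THF, −78 °C; DMF, −78 → 0 °C; aq. NH4Cl; then NaBH4, MeOH, 0 °C
Reagents that add atoms: DMF, CN(C)C=O
Why: The first equivalent of BuLi forms the lithium alkoxide and the second does Br/Li exchange. DMF formylates the aryl lithium (Bouveault), and NaBH4 reduces the resulting aldehyde or its lactol to the benzylic CH2OH.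

**Step 5**
Reactants: 7 (4,4-diethoxybutanenitrile)
Product: 8 (4,4-diethoxybutanal)
Conditions: DIBAL-H (1.05 equiv), toluene, −78 °C; then aq. Rochelle salt, rt
Reagents that add atoms: water, O
Why: DIBAL-H adds one hydride to the nitrile to give an N-aluminated imine. The aqueous Rochelle-salt work-up hydrolyses it to the aldehyde (the oxygen comes from water, NH3 is lost) and leaves the acetal, which is a masked second aldehyde, intact.

**Step 6**
Reactants: 6; 8
Product: 9 (acyclic triol-acetal: 2-[(3,4-dimethoxyphenyl)(aryl)methyl]-4,4-diethoxybutan-1-ol bearing the aryl CH2OH and OTBDPS; C1 and C2 in the target's spatial arrangement)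
Conditions: 8 (3 equiv), the appropriate enantiomer of diphenylprolinol TES ether (20 mol%), (PhO)2P(O)OH (20 mol%), HFIP/CH2Cl2 1:4, 0 → 23 °C, 24 h; then NaBH4, MeOH, 0 °C
Reagents that add atoms: none
Why: Proposed new method: the acid ionises the electron-rich benzhydrol (p-OMe on Ar′, o-OMe on the other ring), and the cation is reversibly held as the 1-arylphthalan by the neighbouring CH2OH. The prolinol amine condenses with 8 to give the E, s-trans enamine, whose one face is shielded by the silyloxy diaryl group. The cation is therefore attacked on the open enamine face, which sets C2. The twisted o,o′-disubstituted aryl ring (OMe on one side, CH2OH on the other) differentiates the two cation faces, which sets C1 relative to C2 (the relation that becomes the 1,2-trans ring). In situ NaBH4 reduction of the α-alkylated aldehyde to the primary alcohol stops C2 epimerisation. The closest known reaction is enamine-catalysed SN1 α-alkylation of aldehydes with stabilised (ferrocenyl, bis-p-aminophenyl, xanthylium) carbocations under Jørgensen–Hayashi catalysis. It has not been shown with an unsymmetrical, ortho-disubstituted diarylmethyl cation that sets two contiguous stereocentres.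

**Step 7**
Reactants: 9
Product: 10 (aryl aldehyde: the benzylic CH2OH oxidised to CHO; the C2 primary alcohol and the acetal are retained)
Conditions: activated MnO2 (15 equiv), CH2Cl2, rt
Reagents that add atoms: none
Why: MnO2 oxidises the electron-rich benzylic alcohol selectively over the unactivated aliphatic one. Neither stereocentre has an acidic α-H, so both are untouched.

**Step 8**
Reactants: 10
Product: 11 (aryl aldehyde / aliphatic aldehyde / primary alcohol; the aliphatic aldehyde is in equilibrium with its 2-hydroxytetrahydrofuran lactol)
Conditions: PPTS (0.3 equiv), acetone/H2O 4:1, 55 °C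
Reagents that add atoms: water, O
Why: Mild acid hydrolysis of the diethyl acetal to the aldehyde (EtOH is lost). The aryl TBDPS ether is stable to these conditions, and the stereocentres are β to the new aldehyde and not epimerisable.

**Step 9**
Reactants: 11
Product: 12 (TBDPS ether of vitekwangin B, (1S,2R)-1-(3,4-dimethoxyphenyl)-2-(hydroxymethyl)-8-methoxy-7-(TBDPSO)-1,2-dihydronaphthalene-3-carbaldehyde)
Conditions: pyrrolidine (20 mol%), AcOH (20 mol%), CH2Cl2, 4 Å MS, 25 °C
Reagents that add atoms: none
Why: Intramolecular enamine aldol condensation. The enamine of the aliphatic aldehyde attacks the aryl aldehyde to close the six-membered ring, and loss of water gives the conjugated enal C3=C4. No stereocentre is created, and the existing ones are not disturbed.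

**Step 10**
Reactants: 12
Product: 13 (vitekwangin B)
Conditions: TBAF/AcOH (1:1), THF, 0 °C
Reagents that add atoms: none
Why: Buffered fluoride removes the aryl silyl ether (desilylation) and leaves the enal, the primary alcohol and both stereocentres intact.

## Compound list
1 | 3-hydroxy-2-methoxybenzaldehyde | COc1c(O)cccc1C=O | starting material
2 | 6-bromo-3-hydroxy-2-methoxybenzaldehyde | COc1c(O)ccc(Br)c1C=O | intermediate
3 | 6-bromo-3-(TBDPS-oxy)-2-methoxybenzaldehyde | COc1c(O[Si](c2ccccc2)(c2ccccc2)C(C)(C)C)ccc(Br)c1C=O | intermediate
4 | 4-bromo-1,2-dimethoxybenzene | COc1ccc(Br)cc1OC | starting material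
5 | (6-bromo-3-(TBDPSO)-2-methoxyphenyl)(3,4-dimethoxyphenyl)methanol (racemic) | COc1ccc(C(O)c2c(Br)ccc(O[Si](c3ccccc3)(c3ccccc3)C(C)(C)C)c2OC)cc1OC | intermediate
6 | (3,4-dimethoxyphenyl)[6-(hydroxymethyl)-2-methoxy-3-(TBDPSO)phenyl]methanol (racemic) | COc1ccc(C(O)c2c(CO)ccc(O[Si](c3ccccc3)(c3ccccc3)C(C)(C)C)c2OC)cc1OC | intermediate
7 | 4,4-diethoxybutanenitrile | N#CCCC(OCC)OCC | starting material
8 | 4,4-diethoxybutanal | O=CCCC(OCC)OCC | intermediate
9 | triol acetal (benzhydryl and C2 centres as drawn) | COc1ccc([C@@H](c2c(CO)ccc(O[Si](c3ccccc3)(c3ccccc3)C(C)(C)C)c2OC)[C@@H](CO)CC(OCC)OCC)cc1OC | intermediate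
10 | aryl aldehyde acetal alcohol | COc1ccc([C@@H](c2c(C=O)ccc(O[Si](c3ccccc3)(c3ccccc3)C(C)(C)C)c2OC)[C@@H](CO)CC(OCC)OCC)cc1OC | intermediate
11 | aryl aldehyde / aliphatic aldehyde / alcohol | COc1ccc([C@@H](c2c(C=O)ccc(O[Si](c3ccccc3)(c3ccccc3)C(C)(C)C)c2OC)[C@@H](CO)CC=O)cc1OC | intermediate
12 | TBDPS-protected vitekwangin B | COc1ccc([C@H]2c3c(ccc(O[Si](c4ccccc4)(c4ccccc4)C(C)(C)C)c3OC)C=C(C=O)[C@@H]2CO)cc1OC | intermediate
13 | vitekwangin B | COc1ccc([C@H]2c3c(ccc(O)c3OC)C=C(C=O)[C@@H]2CO)cc1OC | target

## Totals
Total steps: 10 (step 5 is a convergent side branch that makes aldehyde 8).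
Longest linear sequence: 9 steps (steps 1, 2, 3, 4, 6, 7, 8, 9, 10; compounds 1 → 2 → 3 → 5 → 6 → 9 → 10 → 11 → 12 → 13).

## Three steps most likely to fail
1. **Step 6 (proposed new step).** The cation may not form, or may be trapped as the phthalan, and dr or ee may be modest. Fallback (known chemistry, different approach): couple diol 6 with the achiral pyrrolidine enamine or a silyl enol ether of 8 under Brønsted-acid/HFIP SN1 conditions. Separate the trans diastereomer of 9 chromatographically, resolve its enantiomers by chiral-phase HPLC or lipase-catalysed acylation, and continue from step 7.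
2. **Step 4.** n-BuLi may attack the aryl silyl ether, or the alkoxide/aryl-lithium pair may behave poorly. Fallback: Suzuki–Miyaura coupling of bromide 5 with potassium acetoxymethyltrifluoroborate (Pd/RuPhos, Cs2CO3, dioxane/H2O), then K2CO3/MeOH to cleave the acetate to diol 6.
3. **Step 1.** NBS may also brominate ortho to the phenol (C4). Fallback: silylate 1 first, then use a Comins α-amino-alkoxide (N,N,N′-trimethylethylenediamine/BuLi) ortho-lithiation and quench with 1,2-dibromotetrachloroethane. The only free position ortho to the aldehyde is C6, so this gives bromide 3 regiospecifically.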